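**The trap.** A straight line drawn from an early rate through a progress curve counts no slowing. The flask in question is Saturday's, followed for a while and now asked about later.

| setting | Saturday's | Tuesday's | flask |
|---|---|---|---|
| starting material | 0.17 M | 0.26 M | 0.17 M |
| gas | 50 mM (held) | 50 mM (held) | 50 mM (held) |
| remark | the very flask that is asked about, followed so far | run made earlier |  |
| time |  |  | 1.5 h |

| Saturday's: time / min | Saturday's: target / % | Tuesday's: time / min | Tuesday's: target / % |
|---|---|---|---|
| 2.00 | 0.3 | 5.00 | 0.9 |
| 3.00 | 0.3 | 8.00 | 2.7 |
| 5.00 | 0.3 | 12.0 | 1.4 |
| 8.00 | 3.9 | 20.0 | 5.1 |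
| 12.0 | 3.6 | 25.0 | 6.1 |
| 20.0 | 8.6 | 40.0 | 11.2 |
| 25.0 | 8.4 | 60.0 | 16.5 |

(readings scatter by 1 percentage point)

- amount of target at 1.5 h, in percent of the starting material charged
- concentration of reagent in solution at 1.5 h, in percent of saturation

- at the start none of the gas is in solution
- reagent is what gas becomes in solution

**Starting rate.** The last two readings of Saturday's flask give an apparent first-order constant, the share of the remaining starting material turned into target per minute: 0.00395 min⁻¹. Tuesday's flask, with its larger charge, reads a smaller constant, 0.00301 min⁻¹, so the constant is used for Saturday's charge and is not carried over from Tuesday's.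

**The slowing.** The reckoning here assumes that the rate in Saturday's flask follows c(starting material), which Saturday's readings do not test. The rate then stands at 0.837 of its start after 0.750 h and at 0.701 after 1.5 h. Its mean factor is 0.842, which gives 29.9 % of target. The readings show target, not reagent, so this reckoning offers no figure for reagent.

**The forecast.** It says 36 % of target and 11 % of saturation, holding that “the rate is essentially independent of starting material”. The reckoning here stands lower.

**The flask.** It gives 29.2 % of target and 49.2 % of saturation. In this flask at 0.631 h, intermediate falls back 3.2 times faster than it goes on.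

    starting material ⇌ intermediate + leaving ligand (K = 3.10 × 10⁻⁴ M, k = 0.0167 min⁻¹)
    reagent + intermediate → target (k = 30.3 M⁻¹ min⁻¹)
    gas ⇌ reagent, rate k3*(csat - [reagent]) (kL = 0.0234 min⁻¹)

At 0.750 h the constant gives 16.3 %, and the flask holds 16.2 %.

**Second flask.** For the same flask read at 4.0 h, the constant gives 61.2 %. The computed flask holds 56.7 %.

(The readings are simulated with constants of no real substance.)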